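The benzene ring of the indenone (C-3a, C-4, C-5, C-6, C-7, C-7a) is the ring that is disconnected. It carries the formyl carbon on C-4 and a methyl on C-7 in a para relationship, C-5 and C-6 are bare, and C-3 beside C-3a can hold an oxygen. This is the imprint of 6-methyl-2-pyrone-3-carboxylic acid esterified to a tertiary cyclopentenol. Heating that ester, a trans-4-acyloxy-4-methyl-5-(guaiazulen-3-yl)cyclopent-2-enone, should bring about intramolecular Diels–Alder addition and loss of CO2 in one operation. This forms C-3a–C-4 and C-7–C-7a, the six-membered carbocycle and a sacrificial γ-lactone. The lactone oxygen later leaves to create C-2=C-3, and one enolate bromination–dehydrobromination supplies the arene.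

Key step: step 7

Remarks
- All chiral intermediates are racemic. Each stereo-SMILES shows one enantiomer and defines relative configuration only. The target is achiral.
- Indenone numbering (C-1 carbonyl, C-2 azulenyl, C-3 methyl, C-4 carboxyl or formyl carbon, C-7 methyl) is used from 15 onwards. Guaiazulen-3-yl means 5-isopropyl-3,8-dimethylazulen-1-yl.
- Redox bookkeeping: β-elimination of the lactone of 16 gives a 3a,7a-dihydroindenone that is an isomer of the aromatic indanone. Base alone would drain it there by proton shifts. One two-electron oxidation is therefore unavoidable, and it is built into step 8 at the enolate stage.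
- C-1 stays a ketone in 14 because the carbonyl group disfavours ionisation of the tertiary allylic C–O bond during heating.

Step 1
Reactants: 1 guaiazulene
Product: 3 guaiazulene-3-carbaldehyde, via iminium salt 2 (not isolated)
Conditions: POCl3, DMF, 0 °C → rt; then aq NaOH, 0 °C
Reagents that add atoms: DMF, CN(C)C=O (formyl carbon); water, O (carbonyl oxygen); POCl3, O=P(Cl)(Cl)Cl (counter-ion of 2 only)
Why: Vilsmeier–Haack formylation; C-3 is the only free position of the nucleophilic five-membered ring of 1 (C-1 is blocked by methyl), so the chloroiminium ion attacks there and hydrolysis of 2 releases the aldehyde.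

Step 2
Reactants: 4 2-methylfuran; 3 guaiazulene-3-carbaldehyde
Product: 6 (guaiazulen-3-yl)(5-methylfuran-2-yl)methanol (racemic), via 5-methyl-2-furyllithium 5 (not isolated)
Conditions: 4, n-BuLi, THF, −78 → 0 °C; then 3, −78 °C; H2O quench; used crude
Reagents that add atoms: n-BuLi, [Li]CCCC (lithium of 5 only; nothing from it remains in 6)
Why: α-Lithiation of 2-methylfuran at its only free α-position, then 1,2-addition to the aldehyde at low temperature, where carbonyl addition should outrun deprotonation of the azulene C-4 methyl; the carbinol centre forms racemic and is erased in step 3.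

Step 3
Reactants: 6 (guaiazulen-3-yl)(5-methylfuran-2-yl)methanol
Product: 7 (4RS,5SR)-5-(guaiazulen-3-yl)-4-hydroxy-4-methylcyclopent-2-en-1-one (hydroxyl trans to azulenyl)
Conditions: ZnCl2 (1 equiv), 1,4-dioxane–H2O 4:1, 70 °C, N2, dark
Reagents that add atoms: water, O (the C-4 hydroxyl oxygen)
Why: Piancatelli rearrangement; the azulene-stabilised furfuryl cation takes up water at the methyl-bearing furan carbon, the ring opens to a hydroxypentadienyl cation, and conrotatory 4π closure should set the C-4 hydroxyl and C-5 azulenyl trans, in the mild ZnCl2 medium suited to reactive 5-methylfuryl carbinols.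

Step 4
Reactants: 8 dimethyl malonate; 9 (E)-4-methoxybut-3-en-2-one
Product: 11 methyl 6-methyl-2-oxo-2H-pyran-3-carboxylate, via dimethyl (3-oxobut-1-enyl)malonate 10 (not isolated)
Conditions: NaOMe (1 equiv), MeOH, 0 °C → reflux; then 2 M HCl
Reagents that add atoms: none
Why: Addition–elimination of the malonate anion on the β-methoxy enone gives 10, whose dienolate oxygen lactonises onto one ester (an established 2-pyrone-3-carboxylate synthesis), which places methyl on C-6 and the ester on C-3.

Step 5
Reactants: 11 methyl 6-methyl-2-oxo-2H-pyran-3-carboxylate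
Product: 12 6-methyl-2-oxo-2H-pyran-3-carboxylic acid
Conditions: 6 M HCl, 1,4-dioxane, 80 °C
Reagents that add atoms: water, O
Why: Acid-catalysed ester hydrolysis, chosen because hydroxide would open the electrophilic pyrone ring whereas the ring tolerates aqueous acid.

Step 6
Reactants: 12 6-methyl-2-oxo-2H-pyran-3-carboxylic acid; 7 trans-hydroxycyclopentenone
Product: 14 (1RS,5SR)-5-(guaiazulen-3-yl)-1-methyl-4-oxocyclopent-2-en-1-yl 6-methyl-2-oxo-2H-pyran-3-carboxylate, via pyrone acid chloride 13 (not isolated)
Conditions: 12, (COCl)2, cat. DMF, CH2Cl2, 0 °C → rt, evaporate; then 7, pyridine, DMAP (0.2 equiv), CH2Cl2, 0 °C → rt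
Reagents that add atoms: oxalyl chloride, O=C(Cl)C(=O)Cl (chlorine of 13 only; nothing from it remains in 14)
Why: Acid chloride formation and DMAP-catalysed acylation of the tertiary alcohol, whose hydroxyl lies on the ring face opposite the azulenyl group; only weak amine bases at or below room temperature are used, so the β-acyloxy ketone should not be lost by E1cB elimination, and both stereocentres stay untouched.

Step 7
Reactants: 14 pyrone ester
Product: 16 tricyclic dienyl lactone: 2-(guaiazulen-3-yl)-3,7-dimethyl-3a,7a-dihydroindan-1-one with O-3 lactonised onto the C-4 carboxyl; H-3a and H-7a cis on the face of the C-3 methyl; racemic, via bridged bicyclic lactone 15 (not isolated)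
Conditions: MeCN (0.005 M), 2,6-di-tert-butyl-4-methylpyridine (0.2 equiv), BHT (0.1 equiv), degassed, sealed vessel, 150 °C, dark
Reagents that add atoms: none
Why: The pyrone (diene termini C-3 and C-6) adds suprafacially across the enone alkene in a type 1 intramolecular Diels–Alder reaction to give the 2-oxabicyclo[2.2.2]octenone 15, which at this temperature expels CO2 by retro-[4+2] and leaves the 1,3-cyclohexadiene 16. The closest known reaction type is the thermal intramolecular 2-pyrone/alkene cycloaddition with CO2 extrusion; an ester tether reaching a cyclopentenone has no direct model, which is why the risk of the route is concentrated here. The six-membered carbocycle closes through the two new σ-bonds C-3a–C-4 and C-7–C-7a of the [4+2] event, and the γ-lactone closes at the same moment in the fused mode because the three-atom tether (C-3, O, C=O) spans C-3a and C-4. C-3a and C-7a are set cis to each other by the suprafacial addition and on the face of the C-3 oxygen by the short tether, which can only give a cis-fused five-membered lactone; the trans azulenyl group sits on the opposite face, and endo and exo forms of 15 converge on the same 16. The selectivity needed is regiochemical (carboxyl carbon next to C-3a, methyl next to C-7a), and the tether enforces it because the reversed orientation cannot be reached. The polar solvent raises the share of the s-cis ester rotamer needed for closure, high dilution suppresses bimolecular cycloaddition of 16, and the hindered pyridine traps stray acid that would cleave the tertiary ester.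

Step 8
Reactants: 16 tricyclic dienyl lactone
Product: 19 2-(guaiazulen-3-yl)-3,7-dimethyl-1-oxo-1H-indene-4-carboxylic acid, via 7a-bromo dienyl lactone 17 (not isolated), via 7a-bromo dihydroindenone acid 18 (not isolated)
Conditions: BrCCl3 (1.05 equiv), DBU (3 equiv, added last), CH2Cl2, 0 °C, N2, dark; then 1 M aq citric acid
Reagents that add atoms: BrCCl3, BrC(Cl)(Cl)Cl (bromine of 17 and 18 only; nothing from it remains in 19)
Why: Enolate halogenation–dehydrohalogenation merged with an E1cB opening; DBU forms the extended C-7a enolate and BrCCl3 brominates it (bromination at C-4 or C-6 of the same anion would lead to the same arene), deprotonation at C-2 then expels the lactone carboxylate from C-3 to give C-2=C-3, and loss of HBr across C-3a–C-7a gives the benzene ring, so bromine transfer pre-empts the redox-neutral proton shift to the indanone and all four stereocentres vanish.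

Step 9
Reactants: 19 indenone acid
Product: 20 S-ethyl 2-(guaiazulen-3-yl)-3,7-dimethyl-1-oxo-1H-indene-4-carbothioate
Conditions: EtSH, DCC, DMAP (cat.), CH2Cl2, 0 °C → rt
Reagents that add atoms: ethanethiol, CCS
Why: Steglich-type carbodiimide coupling with a thiol, which activates only the carboxyl group and leaves the ketone, the tetrasubstituted alkene and the azulene alone.

Step 10
Reactants: 20 thioester
Product: 21 2-(guaiazulen-3-yl)-3,7-dimethyl-1-oxo-1H-indene-4-carbaldehyde (target)
Conditions: Et3SiH, Pd/C (10 wt %), acetone, rt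
Reagents that add atoms: none
Why: Fukuyama reduction; palladium inserts into the acyl C–S bond and the silane delivers hydride to give the aldehyde without over-reduction, a process that tolerates ketones, while the tetrasubstituted indenone alkene is too hindered for hydrosilylation.

Compound list
1 | guaiazulene (7-isopropyl-1,4-dimethylazulene) | c1cc(C)c2cc(C(C)C)ccc(C)c1-2 | starting material
2 | N,N-dimethyl(guaiazulen-3-yl)methaniminium dichlorophosphate | C[N+](C)=Cc1cc(C)c2cc(C(C)C)ccc(C)c1-2.[O-]P(=O)(Cl)Cl | intermediate
3 | guaiazulene-3-carbaldehyde (5-isopropyl-3,8-dimethylazulene-1-carbaldehyde) | O=Cc1cc(C)c2cc(C(C)C)ccc(C)c1-2 | intermediate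
4 | 2-methylfuran | Cc1ccco1 | starting material
5 | 5-methyl-2-furyllithium | [Li]c1ccc(C)o1 | intermediate
6 | (guaiazulen-3-yl)(5-methylfuran-2-yl)methanol, racemic | OC(c1ccc(C)o1)c1cc(C)c2cc(C(C)C)ccc(C)c1-2 | intermediate
7 | (4RS,5SR)-5-(guaiazulen-3-yl)-4-hydroxy-4-methylcyclopent-2-en-1-one, OH trans to azulenyl | O=C1C=C[C@@](C)(O)[C@@H]1c1cc(C)c2cc(C(C)C)ccc(C)c1-2 | intermediate
8 | dimethyl malonate | COC(=O)CC(=O)OC | starting material
9 | (E)-4-methoxybut-3-en-2-one | CO/C=C/C(C)=O | starting material
10 | dimethyl 2-[(E)-3-oxobut-1-enyl]malonate | COC(=O)C(/C=C/C(C)=O)C(=O)OC | intermediate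
11 | methyl 6-methyl-2-oxo-2H-pyran-3-carboxylate | COC(=O)c1ccc(C)oc1=O | intermediate
12 | 6-methyl-2-oxo-2H-pyran-3-carboxylic acid | Cc1ccc(C(=O)O)c(=O)o1 | intermediate
13 | 6-methyl-2-oxo-2H-pyran-3-carbonyl chloride | Cc1ccc(C(=O)Cl)c(=O)o1 | intermediate
14 | (1RS,5SR)-5-(guaiazulen-3-yl)-1-methyl-4-oxocyclopent-2-en-1-yl 6-methyl-2-oxo-2H-pyran-3-carboxylate, ester oxygen trans to azulenyl | O=C1C=C[C@@](C)(OC(=O)c2ccc(C)oc2=O)[C@@H]1c3cc(C)c4cc(C(C)C)ccc(C)c3-4 | intermediate
15 | bridged Diels–Alder adduct (drawn endo): γ-lactone and cyclopentanone fused to a 2-oxabicyclo[2.2.2]oct-5-en-3-one whose CO2 bridge spans C-4 and C-7 | O=C1[C@@H](c2cc(C)c3cc(C(C)C)ccc(C)c2-3)[C@]2(C)OC(=O)[C@@]34C=C[C@@](C)(OC3=O)[C@H]1[C@H]24 | intermediate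
16 | tricyclic dienyl lactone: 3a,7a-dihydroindan-1-one, O-3 lactonised onto the C-4 carboxyl, H-3a/H-7a cis and on the face of C-3 methyl and C-2 azulenyl | O=C1[C@@H](c2cc(C)c3cc(C(C)C)ccc(C)c2-3)[C@]2(C)OC(=O)C3=CC=C(C)[C@H]1[C@H]23 | intermediate
17 | 7a-bromo derivative of 16 (Br in place of H-7a, cis ring fusion kept) | O=C1[C@@H](c2cc(C)c3cc(C(C)C)ccc(C)c2-3)[C@]2(C)OC(=O)C3=CC=C(C)[C@@]1(Br)[C@H]23 | intermediate
18 | 7a-bromo-2-(guaiazulen-3-yl)-3,7-dimethyl-1-oxo-3a,7a-dihydro-1H-indene-4-carboxylic acid (H-3a and Br cis) | O=C1C(c2cc(C)c3cc(C(C)C)ccc(C)c2-3)=C(C)[C@@H]2C(C(=O)O)=CC=C(C)[C@]12Br | intermediate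
19 | 2-(guaiazulen-3-yl)-3,7-dimethyl-1-oxo-1H-indene-4-carboxylic acid | CC1=C(c2cc(C)c3cc(C(C)C)ccc(C)c2-3)C(=O)c2c(C)ccc(C(=O)O)c21 | intermediate
20 | S-ethyl 2-(guaiazulen-3-yl)-3,7-dimethyl-1-oxo-1H-indene-4-carbothioate | CC1=C(c2cc(C)c3cc(C(C)C)ccc(C)c2-3)C(=O)c2c(C)ccc(C(=O)SCC)c21 | intermediate
21 | 2-(guaiazulen-3-yl)-3,7-dimethyl-1-oxo-1H-indene-4-carbaldehyde (CNP0233877.0) | CC1=C(c2cc(C)c3cc(C(C)C)ccc(C)c2-3)C(=O)c2c(C)ccc(C=O)c21 | target

Total step count: 10. Longest linear sequence: 8 (steps 1, 2, 3, 6, 7, 8, 9, 10).

Steps most likely to fail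

Step 7.
- **What may go wrong:** the tertiary ester may shed the pyrone acid, by thermal syn-elimination or acid-catalysed cleavage, faster than the cycloaddition occurs. Both π-systems are electron-poor, and the preferred s-trans ester rotamer holds them apart.
- **Fallback (sets out from 1, comes back at 19):** the arene is bought instead of built. 4-Bromotoluene and (E)-crotonoyl chloride with AlCl3 should undergo Friedel–Crafts acylation ortho to the methyl group and then Nazarov-type ring closure ortho to bromine, giving 4-bromo-3,7-dimethylindan-1-one F1. Riley oxidation with SeO2 in aqueous dioxane gives 4-bromo-3,7-dimethylindane-1,2-dione F2. In acetic acid, 1 attacks the more electrophilic C-2 carbonyl through its C-3 (acid-catalysed hydroxyalkylation of an azulene) to give 4-bromo-2-(guaiazulen-3-yl)-2-hydroxy-3,7-dimethylindan-1-one F3. This ionises to an azulene-stabilised cation and loses H-3 to give 4-bromo-2-(guaiazulen-3-yl)-3,7-dimethyl-1H-inden-1-one F4. Hydroxycarbonylation (Pd(OAc)2, dppp, CO, Et3N, aqueous DMF, 90 °C) turns the bromide into 19, and steps 9 and 10 follow unchanged.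

Step 3.
- **What may go wrong:** the azulene may stabilise the carbenium ion from 6 so strongly that conrotatory closure of the ring-opened cation lags. Ring-opened material would then isomerise or oligomerise.
- **Fallback (sets out from 6, comes back at 7):** the rearrangement is split into two known operations with an anionic ring closure. Short exposure of 6 to acetate buffer (pH 4) in aqueous THF at room temperature is carried only as far as hydrolytic furan opening, giving (Z)-1-(guaiazulen-3-yl)hex-3-ene-2,5-dione F5. Dilute aqueous Na2CO3 then closes the ring by intramolecular aldol addition of the more acidic azulenyl-CH2 enolate to the methyl ketone, the way (Z)-enediones are converted into 4-hydroxycyclopentenones. This gives 7. Any C-5 epimer is tolerable because that centre is enolisable and is planarised in step 8.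

Step 8.
- **What may go wrong:** proton shuttling by DBU may outpace bromine transfer and drain material to the indanone oxidation level. The halogen source may also attack the azulene or the C-3 methyl.
- **Fallback (sets out from 16, comes back at 19):** the proton shift is accepted and the oxidation is moved to the five-membered ring. DBU alone in degassed CH2Cl2 should give trans-2-(guaiazulen-3-yl)-3,7-dimethyl-1-oxoindane-4-carboxylic acid F6. LiN(SiMe3)2 (2.1 equiv) in THF at −78 °C, then PhSeCl, gives 2-(phenylselanyl)-2-(guaiazulen-3-yl)-3,7-dimethyl-1-oxoindane-4-carboxylic acid F7. Selenium enters anti to the C-3 methyl and therefore syn to H-3. mCPBA (1 equiv, −78 °C) gives the corresponding selenoxide F8, which on warming undergoes syn-elimination to 19.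

Further compounds
F1 | step 7 | 4-bromo-3,7-dimethylindan-1-one (racemic) | CC1CC(=O)c2c(C)ccc(Br)c21
F2 | step 7 | 4-bromo-3,7-dimethylindane-1,2-dione (racemic) | CC1C(=O)C(=O)c2c(C)ccc(Br)c21
F3 | step 7 | 4-bromo-2-(guaiazulen-3-yl)-2-hydroxy-3,7-dimethylindan-1-one (diastereomer mixture) | CC1c2c(Br)ccc(C)c2C(=O)C1(O)c1cc(C)c2cc(C(C)C)ccc(C)c1-2
F4 | step 7 | 4-bromo-2-(guaiazulen-3-yl)-3,7-dimethyl-1H-inden-1-one | CC1=C(c2cc(C)c3cc(C(C)C)ccc(C)c2-3)C(=O)c2c(C)ccc(Br)c21
F5 | step 3 | (Z)-1-(guaiazulen-3-yl)hex-3-ene-2,5-dione | CC(=O)/C=C\C(=O)Cc1cc(C)c2cc(C(C)C)ccc(C)c1-2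
F6 | step 8 | trans-2-(guaiazulen-3-yl)-3,7-dimethyl-1-oxoindane-4-carboxylic acid (racemic) | O=C1[C@@H](c2cc(C)c3cc(C(C)C)ccc(C)c2-3)[C@H](C)c2c(C(=O)O)ccc(C)c12
F7 | step 8 | 2-(phenylselanyl)-2-(guaiazulen-3-yl)-3,7-dimethyl-1-oxoindane-4-carboxylic acid (Se trans to C-3 methyl, racemic) | O=C1[C@@](c2cc(C)c3cc(C(C)C)ccc(C)c2-3)([Se]c2ccccc2)[C@H](C)c2c(C(=O)O)ccc(C)c12
F8 | step 8 | selenoxide of F7 (configuration at selenium undefined) | O=C1[C@@](c2cc(C)c3cc(C(C)C)ccc(C)c2-3)([Se](=O)c2ccccc2)[C@H](C)c2c(C(=O)O)ccc(C)c12
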